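## Retrosynthetic overview

1. Target ⇐ enol-ether hydrolysis ⇐ methoxynaphthoquinone ⇐ Diels–Alder/dehydrogenation of the labdatriene acid (ozic acid, unmasked from a sulfolene) with 2-methoxy-3-methylbenzoquinone. This copies the presumed biogenetic [4+2] of an ent-labdatrienoic acid with a methylhydroxyquinone.
2. Decalin ⇐ one cationic chair–chair bicyclization of an acyclic (S)-2-methyl-2-alkyloxirane, ended by loss of silicon from C17 (key step). It is the laboratory counterpart of the class 2 cyclase step that turns geranylgeranyl diphosphate into the 8(17)-ene labdane skeleton; C4, C5, C9 and C10 all follow from the one oxirane stereocentre.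
3. Acyclic precursor ⇐ (2E,6E)-farnesyl acetate (terminal allylic oxidation, Sharpless epoxidation, hydride opening, directed allylic silylation) + 3-methyl-3-sulfolene.
4. Order of ring formation: ring A → ring B (same step) → benzenoid ring of the naphthoquinone. The quinone ring comes from a phenol; the sulfolene ring is only a diene mask.

Assumption: the terpenoid half is numbered as a labdane (C1–C20), and the SMILES is read as (4S,5S,9R,10S), an ent-labdane with the C4 carboxyl equatorial (the ozic acid series).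

## Route

Step 1
Reactants: 1 (2E,6E)-3,7,11-trimethyldodeca-2,6,10-trien-1-yl acetate ((E,E)-farnesyl acetate)
Product: 2 (2E,6E,10E)-12-hydroxy-3,7,11-trimethyldodeca-2,6,10-trien-1-yl acetate
Conditions: SeO2 (0.1 equiv), salicylic acid (0.1 equiv), tBuOOH (3 equiv), CH2Cl2, 0 °C to rt
Reagents that add atoms: tert-butyl hydroperoxide, CC(C)(C)OO
Why: SeO2-catalysed allylic (Riley) oxidation, an ene reaction followed by a [2,3]-sigmatropic shift, attacks the terminal, most electron-rich trisubstituted alkene at its (E)-methyl group and leaves the alkene geometry untouched, so only the (E)-allylic alcohol forms and no stereocentre is created.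

Step 2
Reactants: 2 (2E,6E,10E)-12-hydroxy-3,7,11-trimethyldodeca-2,6,10-trien-1-yl acetate
Product: 3 (2E,6E)-9-[(2R,3R)-3-(hydroxymethyl)-3-methyloxiran-2-yl]-3,7-dimethylnona-2,6-dien-1-yl acetate
Conditions: Ti(OiPr)4 (0.1 equiv), D-(−)-diethyl tartrate (0.12 equiv), tBuOOH (2 equiv), 4 Å molecular sieves, CH2Cl2, −20 °C
Reagents that add atoms: tert-butyl hydroperoxide, CC(C)(C)OO
Why: Sharpless asymmetric epoxidation is directed by the free C12 hydroxyl, so only that alkene reacts, and the D-(−)-tartrate titanium complex delivers oxygen to the face that gives the (2R,3R)-oxirane, which fixes the configuration of the future C4.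

Step 3
Reactants: 3 (2E,6E)-9-[(2R,3R)-3-(hydroxymethyl)-3-methyloxiran-2-yl]-3,7-dimethylnona-2,6-dien-1-yl acetate
Product: 4 (2E,6E,11S)-3,7,11-trimethyldodeca-2,6-diene-1,11,12-triol
Conditions: LiAlH4 (2.5 equiv), THF, 0 °C to rt; H2O/NaOH(aq) work-up
Reagents that add atoms: none
Why: Hydride opens the epoxide in SN2 fashion at the less substituted secondary carbon (the C12 alkoxyaluminate also delivers hydride there through a five-membered transition state), so the tertiary C–O bond and its configuration survive as the (11S)-carbinol, while the acetate is reduced off in the same pot.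

Step 4
Reactants: 4 (2E,6E,11S)-3,7,11-trimethyldodeca-2,6-diene-1,11,12-triol
Product: 7 (2Z,6E,11S)-7,11-dimethyl-3-[(trimethylsilyl)methyl]dodeca-2,6-diene-1,11,12-triol, via tetralithio derivative 5 (not isolated), via tetrakis(trimethylsilyl) derivative 6 (not isolated)
Conditions: n-BuLi (5 equiv), TMEDA (5 equiv), Et2O–hexane, 0 °C to rt, 20 h; Me3SiCl (6 equiv), −78 to 0 °C; then K2CO3 (cat.), MeOH, rt
Reagents that add atoms: chlorotrimethylsilane, C[Si](C)(C)Cl
Why: Alkoxide-directed allylic lithiation (Cardillo–Trost dianion chemistry) removes a proton from the methyl group that is cis to the CH2OLi group, C-silylation at that carbon gives the allylsilane with the alkene geometry unchanged, and the three O-silyl groups are methanolysed in the work-up, so no stereocentre is touched.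

Step 5
Reactants: 7 (2Z,6E,11S)-7,11-dimethyl-3-[(trimethylsilyl)methyl]dodeca-2,6-diene-1,11,12-triol
Product: 9 (2S,6E,10Z)-12-bromo-2-hydroxy-2,6-dimethyl-10-[(trimethylsilyl)methyl]dodeca-6,10-dien-1-yl methanesulfonate, via bis(methanesulfonate) 8 (not isolated)
Conditions: MsCl (2.1 equiv), Et3N (3 equiv), CH2Cl2, −40 °C; then LiBr (3 equiv), THF, −40 to 0 °C
Reagents that add atoms: methanesulfonyl chloride, CS(=O)(=O)Cl; lithium bromide, [Li+].[Br-]
Why: Sulfonylation under Et3N takes both primary hydroxyls but not the tertiary one, and bromide then displaces only the allylic mesylate (SN2, Finkelstein type), the neopentyl-type mesylate next to the quaternary carbinol being inert at 0 °C.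

Step 6
Reactants: 9 (2S,6E,10Z)-12-bromo-2-hydroxy-2,6-dimethyl-10-[(trimethylsilyl)methyl]dodeca-6,10-dien-1-yl methanesulfonate; 10 3-methyl-2,5-dihydrothiophene 1,1-dioxide (3-methyl-3-sulfolene)
Product: 12 3-methyl-2-{(2Z,6E)-7-methyl-10-[(2S)-2-methyloxiran-2-yl]-3-[(trimethylsilyl)methyl]deca-2,6-dien-1-yl}-2,5-dihydrothiophene 1,1-dioxide (both epimers at the sulfolene carbon), via epoxy bromide 11 (not isolated)
Conditions: LiN(SiMe3)2 (1.0 equiv), THF, −78 to −20 °C; then 10 (1.2 equiv), HMPA, LiN(SiMe3)2 (1.05 equiv, added last), −78 °C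
Reagents that add atoms: none
Why: The lithium alkoxide closes onto the adjacent primary mesylate (intramolecular Williamson reaction that leaves the C–O bond of the stereocentre untouched, so the (S)-oxirane results), and the 2-lithio-3-sulfolene formed next to the methyl-bearing alkene carbon is trapped at −78 °C by the allylic bromide in an SN2 alkylation before it can ring-open.

Step 7
Reactants: 12 3-methyl-2-{(2Z,6E)-7-methyl-10-[(2S)-2-methyloxiran-2-yl]-3-[(trimethylsilyl)methyl]deca-2,6-dien-1-yl}-2,5-dihydrothiophene 1,1-dioxide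
Product: 13 {(1S,4aS,5R,8aS)-1,4a-dimethyl-6-methylidene-5-[(3-methyl-1,1-dioxo-2,5-dihydrothiophen-2-yl)methyl]decahydronaphthalen-1-yl}methanol
Conditions: MeAlCl2 (3 equiv), CH2Cl2, −78 °C, 30 min; 1 M HCl work-up
Reagents that add atoms: none
Why: Proposed new method: MeAlCl2 coordinates the oxirane oxygen and the neighbouring trisubstituted alkene opens the tertiary C–O bond from the back (inversion, so the (S)-oxirane gives 4S) in a chair–chair cation–olefin cascade in which the aluminated CH2O group, which must leave anti to the forming C4–C5 bond, can lie only in the open equatorial sector (methyl axial), the (E)-alkene gives the trans ring fusion with C5 and C10 fixed relative to C4, the allylsilane adds through C9 with its C11 branch equatorial, and loss of the silyl group from C17 can give only the exocyclic 8(17)-alkene; the closest known reaction type is the Lewis-acid-promoted, epoxide-initiated, allylsilane-terminated polyene cyclization of trisubstituted oxiranes, from which this differs in using a 2-methyl-2-alkyloxirane so that C3 stays CH2 and C4 is formed directly as the methyl/hydroxymethyl quaternary centre.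

Step 8
Reactants: 13 {(1S,4aS,5R,8aS)-1,4a-dimethyl-6-methylidene-5-[(3-methyl-1,1-dioxo-2,5-dihydrothiophen-2-yl)methyl]decahydronaphthalen-1-yl}methanol
Product: 15 (1S,4aS,5R,8aS)-1,4a-dimethyl-6-methylidene-5-[(3-methyl-1,1-dioxo-2,5-dihydrothiophen-2-yl)methyl]decahydronaphthalene-1-carboxylic acid, via aldehyde 14 (not isolated)
Conditions: TEMPO (0.2 equiv), PhI(OAc)2 (2.5 equiv), MeCN–H2O (1:1), rt
Reagents that add atoms: water, O
Why: Oxoammonium (TEMPO) catalysis with PhI(OAc)2 as terminal oxidant takes the primary alcohol to the aldehyde and, through its hydrate, to the acid under near-neutral conditions that leave the exocyclic alkene, the sulfolene and the quaternary C4 centre untouched.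

Step 9
Reactants: 16 3-methoxy-2-methylphenol
Product: 17 2-methoxy-3-methylcyclohexa-2,5-diene-1,4-dione
Conditions: (KSO3)2NO (2.2 equiv), KH2PO4 buffer, H2O–acetone, rt
Reagents that add atoms: potassium nitrosodisulfonate, [K+].[K+].[O]N(S(=O)(=O)[O-])S(=O)(=O)[O-]
Why: Teuber oxidation of a phenol with a free para position gives the para-quinone directly, and no stereocentre is involved.

Step 10
Reactants: 15 (1S,4aS,5R,8aS)-1,4a-dimethyl-6-methylidene-5-[(3-methyl-1,1-dioxo-2,5-dihydrothiophen-2-yl)methyl]decahydronaphthalene-1-carboxylic acid; 17 2-methoxy-3-methylcyclohexa-2,5-diene-1,4-dione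
Product: 21 (1S,4aS,5R,8aS)-5-[(7-methoxy-2,6-dimethyl-5,8-dioxo-5,8-dihydronaphthalen-1-yl)methyl]-1,4a-dimethyl-6-methylidenedecahydronaphthalene-1-carboxylic acid, via ozic acid 18 (not isolated), via Diels–Alder adduct 19 (not isolated), via dihydronaphthoquinone 20 (not isolated)
Conditions: 17 (1.5 equiv), PhMe, 111 °C, argon sparge; then DDQ (2.2 equiv), 60 °C
Reagents that add atoms: none
Why: Cheletropic loss of SO2 (disrotatory, the ring substituent turning outward) unmasks the (E)-diene, which undergoes a thermal Diels–Alder reaction at the unsubstituted double bond of the quinone with its unsubstituted terminus on the carbon β to the more electrophilic carbonyl (the one not deactivated by the vinylogous-ester methoxy group), so the CH2-bearing carbon ends next to the carbonyl flanked by OMe, and DDQ dehydrogenation then aromatises the new ring and erases the adduct stereocentres.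

Step 11
Reactants: 21 (1S,4aS,5R,8aS)-5-[(7-methoxy-2,6-dimethyl-5,8-dioxo-5,8-dihydronaphthalen-1-yl)methyl]-1,4a-dimethyl-6-methylidenedecahydronaphthalene-1-carboxylic acid
Product: 22 (1S,4aS,5R,8aS)-5-[(7-hydroxy-2,6-dimethyl-5,8-dioxo-5,8-dihydronaphthalen-1-yl)methyl]-1,4a-dimethyl-6-methylidenedecahydronaphthalene-1-carboxylic acid (CNP0259461.3)
Conditions: KOH (1 M aq., 5 equiv), MeOH–THF, rt; then 1 M HCl
Reagents that add atoms: potassium hydroxide, [K+].[OH-]
Why: Hydroxide adds to the methoxy-bearing carbon of the vinylogous ester and expels methoxide (addition–elimination), giving the acidic 2-hydroxy-1,4-naphthoquinone as its salt, which is freed on acidification, while the remote decalin stereocentres and the exocyclic alkene are not affected.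

## Compound list

1 | (2E,6E)-3,7,11-trimethyldodeca-2,6,10-trien-1-yl acetate | CC(C)=CCC/C(C)=C/CC/C(C)=C/COC(C)=O | starting material
2 | (2E,6E,10E)-12-hydroxy-3,7,11-trimethyldodeca-2,6,10-trien-1-yl acetate | OC/C(C)=C/CC/C(C)=C/CC/C(C)=C/COC(C)=O | intermediate
3 | (2E,6E)-9-[(2R,3R)-3-(hydroxymethyl)-3-methyloxiran-2-yl]-3,7-dimethylnona-2,6-dien-1-yl acetate | OC[C@@]1(C)O[C@@H]1CC/C(C)=C/CC/C(C)=C/COC(C)=O | intermediate
4 | (2E,6E,11S)-3,7,11-trimethyldodeca-2,6-diene-1,11,12-triol | OC[C@@](C)(O)CCC/C(C)=C/CC/C(C)=C/CO | intermediate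
5 | tetralithio derivative of 4 (three lithium alkoxides, C–Li on the methyl carbon cis to CH2O) | [Li]OC[C@@](C)(O[Li])CCC/C(C)=C/CC/C(C[Li])=C/CO[Li] | intermediate
6 | tetrakis(trimethylsilyl) derivative (three O-silyl groups, one C-silyl group) | C[Si](C)(C)OC[C@@](C)(O[Si](C)(C)C)CCC/C(C)=C/CC/C(C[Si](C)(C)C)=C/CO[Si](C)(C)C | intermediate
7 | (2Z,6E,11S)-7,11-dimethyl-3-[(trimethylsilyl)methyl]dodeca-2,6-diene-1,11,12-triol | OC[C@@](C)(O)CCC/C(C)=C/CC/C(C[Si](C)(C)C)=C/CO | intermediate
8 | (2Z,6E,11S)-11-hydroxy-7,11-dimethyl-3-[(trimethylsilyl)methyl]dodeca-2,6-diene-1,12-diyl dimethanesulfonate | CS(=O)(=O)OC[C@@](C)(O)CCC/C(C)=C/CC/C(C[Si](C)(C)C)=C/COS(C)(=O)=O | intermediate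
9 | (2S,6E,10Z)-12-bromo-2-hydroxy-2,6-dimethyl-10-[(trimethylsilyl)methyl]dodeca-6,10-dien-1-yl methanesulfonate | CS(=O)(=O)OC[C@@](C)(O)CCC/C(C)=C/CC/C(C[Si](C)(C)C)=C/CBr | intermediate
10 | 3-methyl-2,5-dihydrothiophene 1,1-dioxide | CC1=CCS(=O)(=O)C1 | starting material
11 | (2S)-2-{(4E,8Z)-10-bromo-4-methyl-8-[(trimethylsilyl)methyl]deca-4,8-dien-1-yl}-2-methyloxirane | C[C@@]1(CO1)CCC/C(C)=C/CC/C(C[Si](C)(C)C)=C/CBr | intermediate
12 | 3-methyl-2-{(2Z,6E)-7-methyl-10-[(2S)-2-methyloxiran-2-yl]-3-[(trimethylsilyl)methyl]deca-2,6-dien-1-yl}-2,5-dihydrothiophene 1,1-dioxide (sulfolene carbon: both epimers) | C[C@@]1(CO1)CCC/C(C)=C/CC/C(C[Si](C)(C)C)=C/CC2C(C)=CCS2(=O)=O | intermediate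
13 | {(1S,4aS,5R,8aS)-1,4a-dimethyl-6-methylidene-5-[(3-methyl-1,1-dioxo-2,5-dihydrothiophen-2-yl)methyl]decahydronaphthalen-1-yl}methanol (sulfolene carbon: both epimers) | C=C1CC[C@H]2[C@@](C)(CCC[C@]2(C)CO)[C@@H]1CC3C(C)=CCS3(=O)=O | intermediate
14 | (1S,4aS,5R,8aS)-1,4a-dimethyl-6-methylidene-5-[(3-methyl-1,1-dioxo-2,5-dihydrothiophen-2-yl)methyl]decahydronaphthalene-1-carbaldehyde | C=C1CC[C@H]2[C@@](C)(CCC[C@]2(C)C=O)[C@@H]1CC3C(C)=CCS3(=O)=O | intermediate
15 | (1S,4aS,5R,8aS)-1,4a-dimethyl-6-methylidene-5-[(3-methyl-1,1-dioxo-2,5-dihydrothiophen-2-yl)methyl]decahydronaphthalene-1-carboxylic acid | C=C1CC[C@H]2[C@@](C)(CCC[C@]2(C)C(=O)O)[C@@H]1CC3C(C)=CCS3(=O)=O | intermediate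
16 | 3-methoxy-2-methylphenol | COc1cccc(O)c1C | starting material
17 | 2-methoxy-3-methylcyclohexa-2,5-diene-1,4-dione | COC1=C(C)C(=O)C=CC1=O | intermediate
18 | (1S,4aS,5R,8aS)-1,4a-dimethyl-6-methylidene-5-[(2E)-3-methylpenta-2,4-dien-1-yl]decahydronaphthalene-1-carboxylic acid (ozic acid) | C=C1CC[C@H]2[C@@](C)(CCC[C@]2(C)C(=O)O)[C@@H]1C/C=C(C)/C=C | intermediate
19 | cis-fused Diels–Alder adduct: (1S,4aS,5R,8aS)-5-[(7-methoxy-2,6-dimethyl-5,8-dioxo-1,4,4a,5,8,8a-hexahydronaphthalen-1-yl)methyl]-1,4a-dimethyl-6-methylidenedecahydronaphthalene-1-carboxylic acid (three new sp3 centres, diastereomer mixture) | C=C1CC[C@H]2[C@@](C)(CCC[C@]2(C)C(=O)O)[C@@H]1CC3C(C)=CCC4C(=O)C(C)=C(OC)C(=O)C34 | intermediate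
20 | (1S,4aS,5R,8aS)-5-[(7-methoxy-2,6-dimethyl-5,8-dioxo-1,4,5,8-tetrahydronaphthalen-1-yl)methyl]-1,4a-dimethyl-6-methylidenedecahydronaphthalene-1-carboxylic acid (ring CH: both epimers) | C=C1CC[C@H]2[C@@](C)(CCC[C@]2(C)C(=O)O)[C@@H]1CC3C(C)=CCC4=C3C(=O)C(OC)=C(C)C4=O | intermediate
21 | (1S,4aS,5R,8aS)-5-[(7-methoxy-2,6-dimethyl-5,8-dioxo-5,8-dihydronaphthalen-1-yl)methyl]-1,4a-dimethyl-6-methylidenedecahydronaphthalene-1-carboxylic acid | C=C1CC[C@H]2[C@@](C)(CCC[C@]2(C)C(=O)O)[C@@H]1Cc1c(C)ccc2c1C(=O)C(OC)=C(C)C2=O | intermediate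
22 | (1S,4aS,5R,8aS)-5-[(7-hydroxy-2,6-dimethyl-5,8-dioxo-5,8-dihydronaphthalen-1-yl)methyl]-1,4a-dimethyl-6-methylidenedecahydronaphthalene-1-carboxylic acid | C=C1CC[C@H]2[C@@](C)(CCC[C@]2(C)C(=O)O)[C@@H]1Cc1c(C)ccc2c1C(=O)C(O)=C(C)C2=O | target

## Step count and risks

Total step count: 11. Longest linear sequence: 10 steps (steps 1–8, 10 and 11); step 9 is a one-step side branch.

The three steps most likely to fail:

**Step 7 (key bicyclization).** The 2,2-disubstituted oxirane may rearrange to the aldehyde by hydride shift before the alkene engages, and the equatorial/axial choice of the CH2O group at C4 rests on a steric argument only. The fallback builds the decalin by the radical counterpart, which needs no silicon. It sets out from 3 and comes back at 13. K2CO3 in MeOH removes the acetate to give the epoxy diol F3. MsCl/Et3N at −40 °C followed by LiBr converts only the allylic hydroxyl (the one next to the quaternary oxirane carbon is neopentyl-like) and gives the allylic bromide F4. Alkylation of 10 with LiN(SiMe3)2 (2 equiv, −78 °C) gives the sulfolene epoxy alcohol F5. Cp2TiCl (trivalent titanium, made from Cp2TiCl2 and Mn dust, with Me3SiCl and 2,4,6-collidine) opens the trisubstituted epoxide to the tertiary C4 radical. Its 6-endo/6-endo cyclization is steered by the retained C3–O stereocentre and ends by hydrogen loss to the exocyclic alkene, giving the bicyclic diol F6; here too C4 is only sterically biased. 1,1'-Thiocarbonyldiimidazole closes the 1,3-diol to the cyclic thionocarbonate F7, and Bu3SnH/AIBN at 80 °C cleaves the secondary C3–O bond; basic work-up frees the primary alcohol, which is 13.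

**Step 4 (directed lithiation of the unprotected triol).** A tri-alkoxide may metalate sluggishly or aggregate. The fallback masks the diol first. It sets out from 4 and comes back at 7. 2,2-Dimethoxypropane with pyridinium p-toluenesulfonate gives the acetonide alcohol F1 (only the 11,12-diol can form a dioxolane). The same n-BuLi/TMEDA then Me3SiCl sequence, now on a mono-alkoxide, gives the silylated acetonide F2. 80% aqueous AcOH at rt removes the acetonide without touching the allylsilane and gives 7.

**Step 10 (cycloaddition regiochemistry).** The 1-alkyl and 2-methyl groups of the diene direct in opposite senses, so some of the regioisomer with the CH2 group next to the carbonyl flanked by C-methyl is expected. The fallback imposes the orientation with a halogen. It sets out from 17 (and from 15, thermolysed alone in PhMe at 111 °C to 18) and comes back at 20. Br2 then Et3N converts 17 into the bromoquinone F8 (bromine on the carbon next to the carbonyl flanked by OMe). Diene 18 adds across the brominated double bond with its unsubstituted terminus on the CH carbon to give the bromo adduct F9. F9 loses HBr with Et3N to give 20, and one equivalent of DDQ then gives 21 as in the main route.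

## Further compounds

F1 | step 4 | (2E,6E)-3,7-dimethyl-10-[(4S)-2,2,4-trimethyl-1,3-dioxolan-4-yl]deca-2,6-dien-1-ol | CC1(C)OC[C@@](C)(O1)CCC/C(C)=C/CC/C(C)=C/CO
F2 | step 4 | (2Z,6E)-7-methyl-10-[(4S)-2,2,4-trimethyl-1,3-dioxolan-4-yl]-3-[(trimethylsilyl)methyl]deca-2,6-dien-1-ol | CC1(C)OC[C@@](C)(O1)CCC/C(C)=C/CC/C(C[Si](C)(C)C)=C/CO
F3 | step 7 | (2E,6E)-9-[(2R,3R)-3-(hydroxymethyl)-3-methyloxiran-2-yl]-3,7-dimethylnona-2,6-dien-1-ol | OC[C@@]1(C)O[C@@H]1CC/C(C)=C/CC/C(C)=C/CO
F4 | step 7 | [(2R,3R)-3-[(3E,7E)-9-bromo-3,7-dimethylnona-3,7-dien-1-yl]-2-methyloxiran-2-yl]methanol | OC[C@@]1(C)O[C@@H]1CC/C(C)=C/CC/C(C)=C/CBr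
F5 | step 7 | 2-{(2E,6E)-9-[(2R,3R)-3-(hydroxymethyl)-3-methyloxiran-2-yl]-3,7-dimethylnona-2,6-dien-1-yl}-3-methyl-2,5-dihydrothiophene 1,1-dioxide | OC[C@@]1(C)O[C@@H]1CC/C(C)=C/CC/C(C)=C/CC2C(C)=CCS2(=O)=O
F6 | step 7 | (1S,2R,4aS,5R,8aS)-1-(hydroxymethyl)-1,4a-dimethyl-6-methylidene-5-[(3-methyl-1,1-dioxo-2,5-dihydrothiophen-2-yl)methyl]decahydronaphthalen-2-ol | C=C1CC[C@H]2[C@@](C)(CC[C@@H](O)[C@]2(C)CO)[C@@H]1CC3C(C)=CCS3(=O)=O
F7 | step 7 | cyclic thionocarbonate (1,3-dioxane-2-thione) of F6 across the ring hydroxyl and the hydroxymethyl group | C=C1CC[C@H]2[C@@](C)(CC[C@@H](O3)[C@]2(C)COC3=S)[C@@H]1CC4C(C)=CCS4(=O)=O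
F8 | step 10 | 6-bromo-2-methoxy-3-methylcyclohexa-2,5-diene-1,4-dione | COC1=C(C)C(=O)C=C(Br)C1=O
F9 | step 10 | 8a-bromo analogue of adduct 19 (bromine on the ring-fusion carbon next to the carbonyl flanked by OMe) | C=C1CC[C@H]2[C@@](C)(CCC[C@]2(C)C(=O)O)[C@@H]1CC3C(C)=CCC4C(=O)C(C)=C(OC)C(=O)C34Br
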